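**Plan**

- Retrosynthesis: the two acyl groups come off first, then the benzyl C–H bonds (back to an exocyclic benzylidene). The oxolane is then cut at O1–C2 and C3–C4 in one stroke to an enal and an aryl propargylic alcohol. The alkynol is cut at the aryl–alkyne bond.
- Forward: Sonogashira coupling gives the alkynol and pivaloylation gives the enal. One amine/palladium cascade closes the oxolane, the only ring made, and the aldehyde is reduced in the same flask. Acetylation, hydrogenation and methanolysis finish the route.
- Enabling feature: in the oxolane (O1, C2 aryl, C3 CH2OH, C4 benzyl, C5) the hydroxymethyl carbon is a masked aldehyde with C3 as its α-carbon and the O1-bearing C2 as its β-carbon. An enal can therefore take O1 at C2 as an iminium ion and then bond C3 to C4 as an enamine. The C4 benzyl group is a masked arylalkyne.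
- Stereochemistry: C2 and C3 come from the (S)-diphenylprolinol silyl ether catalyst (2S, 2,3-trans). C4 comes from substrate-controlled hydrogenation of the E-benzylidene anti to the C3 acetoxymethyl group (3,4-cis).

Key step: step 3

Assumption: the facial sense of the (S)-catalyst is assigned from the usual model (reagents add opposite the diphenyl(silyloxy)methyl group); the (R)-catalyst would be used if this assignment proved reversed.

**Route**

Step 1
Reactants: 1 4-iodo-1,2-dimethoxybenzene; 2 prop-2-yn-1-ol
Product: 3 3-(3,4-dimethoxyphenyl)prop-2-yn-1-ol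
Conditions: PdCl2(PPh3)2 (2 mol %), CuI (4 mol %), Et3N, THF, rt
Reagents that add atoms: none
Why: Sonogashira coupling of an electron-rich aryl iodide with a terminal alkyne is reliable and tolerates the free propargylic hydroxyl; no stereocenter is formed.

Step 2
Reactants: 4 (E)-coniferaldehyde
Product: 5 2-methoxy-4-[(1E)-3-oxoprop-1-en-1-yl]phenyl 2,2-dimethylpropanoate
Conditions: PivCl, Et3N, DMAP (cat.), CH2Cl2, 0 °C to rt
Reagents that add atoms: pivaloyl chloride, CC(C)(C)C(=O)Cl
Why: DMAP-catalysed O-acylation masks the phenol as a hindered, electron-withdrawing ester that keeps the enal electrophilic for iminium chemistry and should survive amines, cold hydride and hydrogenation; no stereocenter is formed.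

Step 3
Reactants: 3 3-(3,4-dimethoxyphenyl)prop-2-yn-1-ol; 5 2-methoxy-4-[(1E)-3-oxoprop-1-en-1-yl]phenyl 2,2-dimethylpropanoate
Product: 8 4-[(2S,3R,4E)-4-(3,4-dimethoxybenzylidene)-3-(hydroxymethyl)oxolan-2-yl]-2-methoxyphenyl 2,2-dimethylpropanoate, via oxa-Michael adduct 6 (not isolated), via benzylidene aldehyde 7 (not isolated)
Conditions: (S)-α,α-diphenylprolinol trimethylsilyl ether (20 mol %), Pd(PPh3)4 (5 mol %), PhCO2H (20 mol %), THF, 4 °C to rt; then MeOH, NaBH4, −20 °C
Reagents that add atoms: none
Why: Proposed new method: the amine condenses with enal 5 to an iminium ion whose β-carbon (future C2) reversibly takes up the hydroxyl oxygen of 3 (bond O1–C2, adduct 6 as its enamine), the enamine carbon (future C3) then adds anti across the palladium-bound alkyne (bond C3–C4), and protonolysis of the vinyl–palladium bond plus hydrolysis releases 7, which NaBH4 reduces in the same flask before the double bond can move into conjugation. The closest known reaction type is the amine/palladium co-catalysed oxa-Michael–carbocyclisation of β-aryl enals with propargyl alcohol itself, a terminal alkyne; an aryl-capped internal alkyne has not been shown, but it should bind palladium comparably and leaves the tether geometry unchanged. The oxolane ring closes in the 5-exo-dig mode, the enamine carbon reaching the proximal alkyne carbon through the three-atom C2–O1–C5 tether. C2 is set by addition of oxygen to the iminium face opposite the diphenyl(silyloxy)methyl group and, because the oxa-Michael step is reversible, only the matched adduct should cyclise (dynamic kinetic resolution) to give 2S, while C3 is set by enamine attack from the same open face, placing the formyl group trans to the aryl group, and anti addition fixes the E alkene. The step needs 5-exo over 6-endo closure and 1,4- over 1,2-addition of the alcohol: the first is secured by the short tether and by a phosphine–palladium catalyst instead of a strongly cationic π-acid that would polarise the electron-rich arylalkyne toward endo attack, the second by the reversibility of hemiacetal formation and by the pivalate, which makes the iminium ion more electrophilic than a 4-alkoxy analogue.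

Step 4
Reactants: 8 4-[(2S,3R,4E)-4-(3,4-dimethoxybenzylidene)-3-(hydroxymethyl)oxolan-2-yl]-2-methoxyphenyl 2,2-dimethylpropanoate
Product: 9 {(2S,3R,4E)-4-(3,4-dimethoxybenzylidene)-2-[3-methoxy-4-(pivaloyloxy)phenyl]oxolan-3-yl}methyl acetate
Conditions: Ac2O, pyridine, DMAP (cat.), CH2Cl2, 0 °C to rt
Reagents that add atoms: acetic anhydride, CC(=O)OC(C)=O
Why: Standard O-acetylation turns the hydroxymethyl group into a non-coordinating steric shield for the hydrogenation and into a group that leaves together with the pivalate; no stereocenter is touched.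

Step 5
Reactants: 9 {(2S,3R,4E)-4-(3,4-dimethoxybenzylidene)-2-[3-methoxy-4-(pivaloyloxy)phenyl]oxolan-3-yl}methyl acetate
Product: 10 {(2S,3R,4R)-4-(3,4-dimethoxybenzyl)-2-[3-methoxy-4-(pivaloyloxy)phenyl]oxolan-3-yl}methyl acetate
Conditions: H2 (1 atm), Pd/C (5 wt %), EtOAc, rt, stopped after one equivalent of H2
Reagents that add atoms: none
Why: Heterogeneous catalytic hydrogenation adds H2 syn from the face opposite the C3 acetoxymethyl group, which 1,3-allylic strain against the cis aryl group of the E-benzylidene holds pseudo-axial, so the benzyl group should end cis to the acetoxymethyl group (4R), while the electron-poor aryl pivalate disfavours hydrogenolysis of the benzylic ring C–O bond.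

Step 6
Reactants: 10 {(2S,3R,4R)-4-(3,4-dimethoxybenzyl)-2-[3-methoxy-4-(pivaloyloxy)phenyl]oxolan-3-yl}methyl acetate
Product: 11 4'-O-methyllariciresinol, 4-[(2S,3R,4R)-4-(3,4-dimethoxybenzyl)-3-(hydroxymethyl)oxolan-2-yl]-2-methoxyphenol
Conditions: K2CO3 (0.3 equiv), MeOH, rt; NH4Cl work-up
Reagents that add atoms: none
Why: Base-catalysed transesterification with methanol should remove the aryl pivalate and the primary acetate in one operation under conditions too mild to open the p-hydroxybenzylic ether, leaving the three stereocenters untouched.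

**Compound list**

1 | 4-iodo-1,2-dimethoxybenzene | COc1ccc(I)cc1OC | starting material
2 | prop-2-yn-1-ol | C#CCO | starting material
3 | 3-(3,4-dimethoxyphenyl)prop-2-yn-1-ol | COc1ccc(C#CCO)cc1OC | intermediate
4 | (E)-coniferaldehyde, (2E)-3-(4-hydroxy-3-methoxyphenyl)prop-2-enal | COc1cc(/C=C/C=O)ccc1O | starting material
5 | 2-methoxy-4-[(1E)-3-oxoprop-1-en-1-yl]phenyl 2,2-dimethylpropanoate | COc1cc(/C=C/C=O)ccc1OC(=O)C(C)(C)C | intermediate
6 | 4-[(1S)-1-{[3-(3,4-dimethoxyphenyl)prop-2-yn-1-yl]oxy}-3-oxopropyl]-2-methoxyphenyl 2,2-dimethylpropanoate (present as its enamine with the catalyst) | COc1cc([C@H](CC=O)OCC#Cc2ccc(OC)c(OC)c2)ccc1OC(=O)C(C)(C)C | intermediate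
7 | 4-[(2S,3S,4E)-4-(3,4-dimethoxybenzylidene)-3-formyloxolan-2-yl]-2-methoxyphenyl 2,2-dimethylpropanoate | COc1cc([C@H]2OC/C(=C/c3ccc(OC)c(OC)c3)[C@@H]2C=O)ccc1OC(=O)C(C)(C)C | intermediate
8 | 4-[(2S,3R,4E)-4-(3,4-dimethoxybenzylidene)-3-(hydroxymethyl)oxolan-2-yl]-2-methoxyphenyl 2,2-dimethylpropanoate | COc1cc([C@H]2OC/C(=C/c3ccc(OC)c(OC)c3)[C@@H]2CO)ccc1OC(=O)C(C)(C)C | intermediate
9 | {(2S,3R,4E)-4-(3,4-dimethoxybenzylidene)-2-[3-methoxy-4-(pivaloyloxy)phenyl]oxolan-3-yl}methyl acetate | COc1cc([C@H]2OC/C(=C/c3ccc(OC)c(OC)c3)[C@@H]2COC(C)=O)ccc1OC(=O)C(C)(C)C | intermediate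
10 | {(2S,3R,4R)-4-(3,4-dimethoxybenzyl)-2-[3-methoxy-4-(pivaloyloxy)phenyl]oxolan-3-yl}methyl acetate | COc1cc([C@H]2OC[C@H](Cc3ccc(OC)c(OC)c3)[C@@H]2COC(C)=O)ccc1OC(=O)C(C)(C)C | intermediate
11 | 4'-O-methyllariciresinol | COc1cc([C@H]2OC[C@H](Cc3ccc(OC)c(OC)c3)[C@@H]2CO)ccc1O | target

**Count**

Total steps: 6. Longest linear sequence: 5 (steps 2 to 6 from 4, or steps 1, 3, 4, 5, 6 from 1).

**Steps most likely to fail**

1. Step 3 (proposed new method). The carbocyclisation may stall on the internal arylalkyne, close in the 6-endo mode, or let the exocyclic double bond migrate into conjugation before reduction, which would erase the C3 centre. The fallback uses known reaction types only: it makes O1–C2 first and closes C3–C4 by a radical cyclisation. It sets out from 5 and 3 and comes back at 8.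
   - Luche reduction of 5 (NaBH4, CeCl3·7H2O, MeOH, 0 °C) should give the coniferyl alcohol 4-O-pivalate F1.
   - Boc2O with DMAP should convert it into the allylic tert-butyl carbonate F2.
   - Iridium-catalysed asymmetric allylic etherification of F2 with alkynol 3 ([Ir(cod)Cl]2, chiral phosphoramidite of the series that gives the S ether, K3PO4, THF) should give the branched propargylic ether F3.
   - mCPBA (NaHCO3, CH2Cl2) should epoxidise the terminal vinyl group to the oxirane F4; it forms as both epimers at the oxirane carbon, which is of no consequence because that carbon becomes the radical.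
   - The trivalent titanium reagent Cp2TiCl (from Cp2TiCl2 and Zn, THF) should open the oxirane to the secondary radical, which closes 5-exo-dig onto the arylalkyne (2,3-trans). This should give 8 together with its Z isomer F5.
   - The mixture goes through step 4 (the Z acetate F6 accompanies 9), and both alkene isomers converge on 10 in step 5.

2. Step 5. Hydrogen delivery may discriminate poorly between the faces (giving the 3,4-trans epimer), and the benzylic or allylic ring C–O bonds may be hydrogenolysed on the metal surface. The fallback sets out from 9 and comes back at 10. It replaces surface hydrogenation by a stepwise metal-hydride hydrogen-atom-transfer reduction (Mn(dpm)3, PhSiH3, t-BuOOH, i-PrOH, rt). The first hydrogen atom should go to C4 from the open face to give the benzylic radical, and no metal surface is present to cleave C–O bonds. This fallback makes no new compound (F0).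

3. Step 6. Cleavage of the hindered aryl ester may be incomplete, or the phenoxide may trigger opening of the p-hydroxybenzylic ether through a quinone methide, epimerising C2. The fallback sets out from 10 and comes back at 11. Both esters are removed reductively with i-Bu2AlH (CH2Cl2, −78 °C, Rochelle salt work-up), so that no free phenoxide sits in a protic basic medium. This fallback makes no new compound (F0).

**Further compounds**

F1 | step 3 | 4-[(1E)-3-hydroxyprop-1-en-1-yl]-2-methoxyphenyl 2,2-dimethylpropanoate | COc1cc(/C=C/CO)ccc1OC(=O)C(C)(C)C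
F2 | step 3 | tert-butyl (2E)-3-[3-methoxy-4-(pivaloyloxy)phenyl]prop-2-en-1-yl carbonate | CC(C)(C)OC(=O)OC/C=C/c1ccc(OC(=O)C(C)(C)C)c(OC)c1
F3 | step 3 | 4-[(1S)-1-{[3-(3,4-dimethoxyphenyl)prop-2-yn-1-yl]oxy}prop-2-en-1-yl]-2-methoxyphenyl 2,2-dimethylpropanoate | COc1cc([C@H](C=C)OCC#Cc2ccc(OC)c(OC)c2)ccc1OC(=O)C(C)(C)C
F4 | step 3 | 4-[(R)-{[3-(3,4-dimethoxyphenyl)prop-2-yn-1-yl]oxy}(oxiran-2-yl)methyl]-2-methoxyphenyl 2,2-dimethylpropanoate, both epimers at the oxirane carbon | COc1cc([C@H](C2CO2)OCC#Cc3ccc(OC)c(OC)c3)ccc1OC(=O)C(C)(C)C
F5 | step 3 | 4-[(2S,3R,4Z)-4-(3,4-dimethoxybenzylidene)-3-(hydroxymethyl)oxolan-2-yl]-2-methoxyphenyl 2,2-dimethylpropanoate | COc1cc([C@H]2OC/C(=C\c3ccc(OC)c(OC)c3)[C@@H]2CO)ccc1OC(=O)C(C)(C)C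
F6 | step 3 | {(2S,3R,4Z)-4-(3,4-dimethoxybenzylidene)-2-[3-methoxy-4-(pivaloyloxy)phenyl]oxolan-3-yl}methyl acetate | COc1cc([C@H]2OC/C(=C\c3ccc(OC)c(OC)c3)[C@@H]2COC(C)=O)ccc1OC(=O)C(C)(C)C
F0 | step 5 | none | none
F0 | step 6 | none | none
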